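**Retrosynthetic overview**

1. Germacrane numbering is used: ring C1–C10, lactone O on C6, ester O on C8, C11=C13, C12 lactone carbonyl, C14 methyl on C10, C15H2OH on C4. The strategy rests on the ring ketone C3: inside the ten-membered ring it is bonded only to the alkene carbons C2 and C4, so it is excised as CO, which opens the carbocycle to a chain carrying a Z alkenyl iodide at C4 and an E alkenylstannane at C2.
2. The chain is cut at C6–C7 into a Z β-iodoenal (C15, C4–C6, from but-2-yne-1,4-diol) and an alkyne–stannane (C7–C10, C1, C2, from (E)-3-methylpent-2-en-4-yn-1-ol plus one carbon from the Ohira–Bestmann reagent).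
3. C10 comes from an asymmetric epoxidation followed by hydride opening, C6 from a catalytic alkenylzinc addition, C7 and C8 from a second, matched epoxidation; the side-chain centre is bought.
4. Ring order: γ-lactone first (the C11 carbanion of a C6 phosphonoacetate opens the 7,8-epoxide at C7), ten-membered carbocycle second (CO stitched between C2 and C4), then C13 from formaldehyde and desilylation.

Key step: step 15

Remark: C11 of the α-phosphono lactones is epimerisable and is destroyed by the methylenation, so it is carried as a mixture; the trans epimer is drawn.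

**Route**

Step 1
Reactants: 1 but-2-yne-1,4-diol
Product: 2 4-[(tert-butyldimethylsilyl)oxy]but-2-yn-1-ol
Conditions: TBSCl (1 equiv), imidazole, 1 in threefold excess, THF/DMF, 0 °C to rt
Reagents that add atoms: tert-butyldimethylsilyl chloride, CC(C)(C)[Si](C)(C)Cl
Why: Statistical monosilylation (silyl ether formation) of a cheap symmetrical diol used in excess, the surplus diol being removed by aqueous extraction.

Step 2
Reactants: 2 4-[(tert-butyldimethylsilyl)oxy]but-2-yn-1-ol
Product: 4 (2Z)-4-[(tert-butyldimethylsilyl)oxy]-3-iodobut-2-en-1-ol, via vinylalanate 3 (not isolated)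
Conditions: NaAlH2(OCH2CH2OMe)2, THF, 0 °C; then I2, −78 °C to 0 °C
Reagents that add atoms: iodine, II
Why: Hydroxyl-directed trans-hydroalumination of the propargylic alcohol gives the cyclic alkoxyvinylalanate 3 with aluminium on C4, and iodinolysis with retention puts iodine on C4 cis to the carbinol arm, which fixes the Z geometry of C4=C5.

Step 3
Reactants: 4 (2Z)-4-[(tert-butyldimethylsilyl)oxy]-3-iodobut-2-en-1-ol
Product: 5 (2Z)-4-[(tert-butyldimethylsilyl)oxy]-3-iodobut-2-enal
Conditions: MnO2, CH2Cl2, rt, dark
Reagents that add atoms: none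
Why: Chemoselective MnO2 oxidation of the allylic alcohol gives the C6 aldehyde under neutral conditions that should leave the Z iodoalkene unisomerised; the enal is used at once.

Step 4
Reactants: 6 (2E)-3-methylpent-2-en-4-yn-1-ol
Product: 7 (2E,4E)-3-methyl-5-(tributylstannyl)penta-2,4-dien-1-ol
Conditions: Bu3SnH (slow addition), PdCl2(PPh3)2 (2 mol%), THF, 0 °C
Reagents that add atoms: tributyltin hydride, CCCC[SnH](CCCC)CCCC
Why: Palladium-catalysed syn hydrostannation places tin on the terminal alkyne carbon C2 and gives the E alkene (a minor internal regioisomer is separable), and it is done first because the later aluminium hydride step would reduce a propargylic alkoxide or attack an alkynyl epoxide in the conjugate sense, whereas an alkenylstannane is inert to it.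

Step 5
Reactants: 7 (2E,4E)-3-methyl-5-(tributylstannyl)penta-2,4-dien-1-ol
Product: 8 [(2S,3S)-3-methyl-3-[(E)-2-(tributylstannyl)ethenyl]oxiran-2-yl]methanol
Conditions: Ti(OiPr)4 (10 mol%), L-(+)-diethyl tartrate (12 mol%), tBuOOH, 4 Å molecular sieves, CH2Cl2, −20 °C
Reagents that add atoms: tert-butyl hydroperoxide, CC(C)(C)OO
Why: Katsuki–Sharpless asymmetric epoxidation acts only on the alkene allylic to the free hydroxyl (C9=C10), and with the L-(+)-tartrate the usual face rule for an E trisubstituted allylic alcohol should give the (2S,3S) epoxide, which sets C10.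

Step 6
Reactants: 8 [(2S,3S)-3-methyl-3-[(E)-2-(tributylstannyl)ethenyl]oxiran-2-yl]methanol
Product: 9 (3R,4E)-3-methyl-5-(tributylstannyl)pent-4-ene-1,3-diol
Conditions: NaAlH2(OCH2CH2OMe)2, THF, −20 °C to 0 °C
Reagents that add atoms: none
Why: Alkoxide-directed reductive opening of a 2,3-epoxy alcohol, in which the aluminium hydride bound to the C8 oxygen delivers hydride to C9 through a five-membered transition state, so the C9–O bond is removed while the hindered tertiary C10–O bond and its configuration are kept in the 1,3-diol.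

Step 7
Reactants: 9 (3R,4E)-3-methyl-5-(tributylstannyl)pent-4-ene-1,3-diol
Product: 10 tributyl[(1E,3R)-3-methyl-3,5-bis[(triethylsilyl)oxy]pent-1-en-1-yl]stannane
Conditions: Et3SiOTf, 2,6-lutidine, CH2Cl2, −78 °C to 0 °C
Reagents that add atoms: triethylsilyl trifluoromethanesulfonate, CC[Si](CC)(CC)OS(=O)(=O)C(F)(F)F
Why: Silyl ether formation with the silyl triflate, which is reactive enough for the hindered tertiary allylic C10 hydroxyl, the lutidine buffer shielding the alkenylstannane from acid.

Step 8
Reactants: 10 tributyl[(1E,3R)-3-methyl-3,5-bis[(triethylsilyl)oxy]pent-1-en-1-yl]stannane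
Product: 11 (3R,4E)-3-methyl-3-[(triethylsilyl)oxy]-5-(tributylstannyl)pent-4-enal
Conditions: (COCl)2, DMSO, CH2Cl2, −78 °C to −40 °C; Et3N, to 0 °C
Reagents that add atoms: none
Why: Swern oxidation applied directly to the bis-silyl ether, in which the chlorosulfonium reagent cleaves only the unhindered primary triethylsilyl ether and oxidises it in the same operation to the C8 aldehyde, the tertiary silyl ether staying in place.

Step 9
Reactants: 11 (3R,4E)-3-methyl-3-[(triethylsilyl)oxy]-5-(tributylstannyl)pent-4-enal; 12 dimethyl (1-diazo-2-oxopropyl)phosphonate (Ohira–Bestmann reagent)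
Product: 13 tributyl[(1E,3R)-3-methyl-3-[(triethylsilyl)oxy]hex-1-en-5-yn-1-yl]stannane
Conditions: K2CO3, MeOH, 0 °C to rt
Reagents that add atoms: none
Why: Ohira–Bestmann (Seyferth–Gilbert) homologation, in which the diazomethylphosphonate anion released by methanolysis adds to the aldehyde and loss of phosphate and N2 gives the terminal alkyne with C7 from the reagent, under conditions mild enough for a β-silyloxy aldehyde.

Step 10
Reactants: 13 tributyl[(1E,3R)-3-methyl-3-[(triethylsilyl)oxy]hex-1-en-5-yn-1-yl]stannane; 5 (2Z)-4-[(tert-butyldimethylsilyl)oxy]-3-iodobut-2-enal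
Product: 16 (2Z,4S,5E,8R,9E)-1-[(tert-butyldimethylsilyl)oxy]-2-iodo-8-methyl-8-[(triethylsilyl)oxy]-10-(tributylstannyl)deca-2,5,9-trien-4-ol (bis-allylic alcohol; 6S and 10R in germacrane numbering), via alkenylborane 14 (not isolated), via alkenylzinc 15 (not isolated)
Conditions: Cy2BH, toluene, 0 °C to rt; Me2Zn, −78 °C; (−)-MIB (5 mol%), then 5, −30 °C to 0 °C; aq. NH4Cl
Reagents that add atoms: none
Why: Syn hydroboration of the terminal alkyne gives the E alkenylborane 14 (the internal stannylalkene is left), boron-to-zinc exchange gives alkenylzinc 15, and its amino-alcohol-catalysed 1,2-addition to the enal forms C6–C7; the (−)-MIB zinc alkoxide should steer the alkenyl group to the Si face of the aldehyde, as it does with arenecarbaldehydes, which gives the 6S alcohol, and any minor C6 epimer is the mismatched, slow substrate of step 11.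

Step 11
Reactants: 16 bis-allylic alcohol (6S,10R)
Product: 17 erythro 7,8-epoxy alcohol (16 with a trans 7,8-epoxide; 6R 7R 8R 10R)
Conditions: Ti(OiPr)4 (20 mol%), D-(−)-diisopropyl tartrate (24 mol%), tBuOOH, 4 Å molecular sieves, CH2Cl2, −20 °C
Reagents that add atoms: tert-butyl hydroperoxide, CC(C)(C)OO
Why: Katsuki–Sharpless epoxidation of a secondary allylic alcohol in its matched sense, the C6 epimer in hand being the fast-reacting one with the D-(−)-tartrate reagent and giving the erythro epoxide that sets C7 and C8; the iodoalkene is deactivated and is the mismatched allylic partner, and the stannylalkene has no free allylic hydroxyl, so both should survive.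

Step 12
Reactants: 17 erythro 7,8-epoxy alcohol; 18 2-(diethoxyphosphoryl)acetic acid
Product: 19 C6 2-(diethoxyphosphoryl)acetate of epoxy alcohol 17
Conditions: DCC, DMAP (cat.), CH2Cl2, 0 °C to rt
Reagents that add atoms: none
Why: Steglich esterification acylates the only free hydroxyl (C6) under near-neutral conditions that the epoxide, both silyl ethers, the iodoalkene and the stannane tolerate.

Step 13
Reactants: 19 epoxy phosphonoacetate
Product: 20 trans α-(diethoxyphosphoryl) γ-lactone with free C8 hydroxyl (6S 7R 8R 10R; C11 drawn trans)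
Conditions: LiCl, DBU, MeCN, 0 °C to rt; pH 7 buffer at 0 °C
Reagents that add atoms: none
Why: Intramolecular alkylation of the lithium-chelated phosphonoacetate carbanion by the epoxide (lactone-forming 5-exo-tet closure), in which C11 attacks C7 from the side opposite the C7–O bond, so C7 is inverted, C8 keeps its oxygen and configuration, the C6 and C7 substituents end up trans on the lactone, and the cold neutral quench forestalls lactone or phosphoryl migration to the new C8 hydroxyl.

Step 14
Reactants: 20 α-phosphono lactone alcohol; 21 (2R)-2-methylbutanoic acid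
Product: 23 seco precursor (C8 (2R)-2-methylbutanoate of 20: Z iodide at C4 and E stannane at C2), via mixed anhydride 22 (not isolated)
Conditions: 2,4,6-trichlorobenzoyl chloride, Et3N, THF, rt; then 20, DMAP, toluene, rt
Reagents that add atoms: none
Why: Yamaguchi esterification through the mixed anhydride 22 acylates the hindered secondary C8 hydroxyl without touching C8 or the side-chain stereocentre, and acylation outruns any lactone migration.

Step 15
Reactants: 23 seco precursor; 24 carbon monoxide
Product: 25 ten-membered (1E,4Z)-dienone fused to the α-phosphono lactone (6R 7R 8R 10R)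
Conditions: Pd2(dba)3 (10 mol%), AsPh3 (40 mol%), CO (3 atm), NMP/THF, 50 °C, 23 added by syringe pump to a final 1 mM
Reagents that add atoms: none
Why: Zerovalent palladium inserts into the C4–I bond with retention, CO migrates in to give the Z alkenoyl palladium species, the E stannane hands over C2 with retention, and reductive elimination from the acyl(alkenyl)palladium makes C3–C4 and C2–C3 in one operation. The closest known reaction type is the intramolecular carbonylative Stille coupling of an alkenyl halide or triflate with an alkenylstannane to a macrocyclic divinyl ketone; a ten-membered ring is smaller than the usual cases and is the accepted risk. The carbocycle closes by acyl–alkenyl reductive elimination from an eleven-membered palladacycle, on a chain already bent by the trans lactone and the quaternary C10. No stereocentre is formed, and the Z (C4=C5) and E (C1=C2) geometries are carried over because every elementary step at the sp2 carbons is stereoretentive. The step needs carbonylative closure to beat direct coupling and oligomerisation: direct coupling would require a nine-membered E,Z-diene and cannot compete, CO pressure keeps the acyl palladium populated, and slow addition at high dilution suppresses intermolecular coupling. The C6 oxygen is already acylated, so no butenolide can trap the acyl palladium, the exocyclic methylene is still masked as the phosphonate, so no acrylate invites acylpalladation, and the neutral medium leaves C11–H, the C8 ester and both silyl ethers alone.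

Step 16
Reactants: 25 macrocyclic α-phosphono lactone; 26 formaldehyde
Product: 27 α-methylene lactone with C15 OTBS and C10 OTES (bis-silyl ether of the target)
Conditions: K2CO3, 37% aq. CH2O, THF, 0 °C to rt
Reagents that add atoms: none
Why: Horner–Wadsworth–Emmons methylenation of the α-phosphono lactone with formaldehyde installs C13 under mild carbonate conditions that should spare the C8 ester and the dienone, and it removes the C11 stereocentre.

Step 17
Reactants: 27 bis-silyl ether of the target
Product: 28 target CNP0232405.1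
Conditions: HF·pyridine, pyridine, THF, 0 °C to rt
Reagents that add atoms: none
Why: Fluoride-mediated desilylation in a pyridine-buffered medium removes the primary allylic TBS ether and the tertiary TES ether without harming the α-methylene lactone, the ester or the dienone.

**Compound list**

1 | but-2-yne-1,4-diol | OCC#CCO | starting material
2 | 4-[(tert-butyldimethylsilyl)oxy]but-2-yn-1-ol | OCC#CCO[Si](C)(C)C(C)(C)C | intermediate
3 | sodium cyclic alkoxyvinylalanate from 2 (Al on C4, not isolated) | COCCO[Al-]1(OCCOC)OCC=C1CO[Si](C)(C)C(C)(C)C.[Na+] | intermediate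
4 | (2Z)-4-[(tert-butyldimethylsilyl)oxy]-3-iodobut-2-en-1-ol | OC/C=C(\I)CO[Si](C)(C)C(C)(C)C | intermediate
5 | (2Z)-4-[(tert-butyldimethylsilyl)oxy]-3-iodobut-2-enal | O=C/C=C(\I)CO[Si](C)(C)C(C)(C)C | intermediate
6 | (2E)-3-methylpent-2-en-4-yn-1-ol | C#C/C(C)=C/CO | starting material
7 | (2E,4E)-3-methyl-5-(tributylstannyl)penta-2,4-dien-1-ol | OC/C=C(C)/C=C/[Sn](CCCC)(CCCC)CCCC | intermediate
8 | [(2S,3S)-3-methyl-3-[(E)-2-(tributylstannyl)ethenyl]oxiran-2-yl]methanol | OC[C@@H]1O[C@@]1(C)/C=C/[Sn](CCCC)(CCCC)CCCC | intermediate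
9 | (3R,4E)-3-methyl-5-(tributylstannyl)pent-4-ene-1,3-diol | OCC[C@@](C)(O)/C=C/[Sn](CCCC)(CCCC)CCCC | intermediate
10 | tributyl[(1E,3R)-3-methyl-3,5-bis[(triethylsilyl)oxy]pent-1-en-1-yl]stannane | CC[Si](CC)(CC)OCC[C@@](C)(O[Si](CC)(CC)CC)/C=C/[Sn](CCCC)(CCCC)CCCC | intermediate
11 | (3R,4E)-3-methyl-3-[(triethylsilyl)oxy]-5-(tributylstannyl)pent-4-enal | O=CC[C@@](C)(O[Si](CC)(CC)CC)/C=C/[Sn](CCCC)(CCCC)CCCC | intermediate
12 | dimethyl (1-diazo-2-oxopropyl)phosphonate | CC(=O)C(=[N+]=[N-])P(=O)(OC)OC | starting material
13 | tributyl[(1E,3R)-3-methyl-3-[(triethylsilyl)oxy]hex-1-en-5-yn-1-yl]stannane | C#CC[C@@](C)(O[Si](CC)(CC)CC)/C=C/[Sn](CCCC)(CCCC)CCCC | intermediate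
14 | E alkenyl(dicyclohexyl)borane from 13 (boron on C7, not isolated) | C1CCCCC1B(C1CCCCC1)/C=C/C[C@@](C)(O[Si](CC)(CC)CC)/C=C/[Sn](CCCC)(CCCC)CCCC | intermediate
15 | E alkenyl(methyl)zinc from 14 (zinc on C7, not isolated) | C[Zn]/C=C/C[C@@](C)(O[Si](CC)(CC)CC)/C=C/[Sn](CCCC)(CCCC)CCCC | intermediate
16 | (2Z,4S,5E,8R,9E)-1-[(tert-butyldimethylsilyl)oxy]-2-iodo-8-methyl-8-[(triethylsilyl)oxy]-10-(tributylstannyl)deca-2,5,9-trien-4-ol | O[C@H](/C=C(\I)CO[Si](C)(C)C(C)(C)C)/C=C/C[C@@](C)(O[Si](CC)(CC)CC)/C=C/[Sn](CCCC)(CCCC)CCCC | intermediate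
17 | erythro 7,8-epoxy alcohol: 16 with a trans 7,8-epoxide (germacrane 6R,7R,8R,10R) | O[C@H](/C=C(\I)CO[Si](C)(C)C(C)(C)C)[C@H]1O[C@@H]1C[C@@](C)(O[Si](CC)(CC)CC)/C=C/[Sn](CCCC)(CCCC)CCCC | intermediate
18 | 2-(diethoxyphosphoryl)acetic acid | CCOP(=O)(OCC)CC(=O)O | starting material
19 | C6 2-(diethoxyphosphoryl)acetate of 17 | CCOP(=O)(OCC)CC(=O)O[C@H](/C=C(\I)CO[Si](C)(C)C(C)(C)C)[C@H]1O[C@@H]1C[C@@](C)(O[Si](CC)(CC)CC)/C=C/[Sn](CCCC)(CCCC)CCCC | intermediate
20 | trans α-(diethoxyphosphoryl) γ-lactone (O–C6–C7–C11–C12) with free C8 hydroxyl (germacrane 6S,7R,8R,10R; C11 drawn trans) | CCOP(=O)(OCC)[C@@H]1C(=O)O[C@H](/C=C(\I)CO[Si](C)(C)C(C)(C)C)[C@H]1[C@@H](C[C@@](C)(O[Si](CC)(CC)CC)/C=C/[Sn](CCCC)(CCCC)CCCC)O | intermediate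
21 | (2R)-2-methylbutanoic acid | CC[C@@H](C)C(=O)O | starting material
22 | (2R)-2-methylbutanoic 2,4,6-trichlorobenzoic anhydride (not isolated) | CC[C@@H](C)C(=O)OC(=O)c1c(Cl)cc(Cl)cc1Cl | intermediate
23 | seco precursor: C8 (2R)-2-methylbutanoate of 20, Z iodide at C4, E stannane at C2 | CCOP(=O)(OCC)[C@@H]1C(=O)O[C@H](/C=C(\I)CO[Si](C)(C)C(C)(C)C)[C@H]1[C@@H](C[C@@](C)(O[Si](CC)(CC)CC)/C=C/[Sn](CCCC)(CCCC)CCCC)OC(=O)[C@H](C)CC | intermediate
24 | carbon monoxide | [C-]#[O+] | starting material
25 | ten-membered (1E,4Z)-3-oxo dienone fused to the α-phosphono 12,6-lactone, C15 OTBS, C10 OTES, C8 ester (germacrane 6R,7R,8R,10R) | CCOP(=O)(OCC)[C@@H]1C(=O)O[C@@H]2/C=C(/CO[Si](C)(C)C(C)(C)C)C(=O)/C=C/[C@](C)(O[Si](CC)(CC)CC)C[C@@H](OC(=O)[C@H](C)CC)[C@@H]12 | intermediate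
26 | formaldehyde | C=O | starting material
27 | 15-O-TBS, 10-O-TES ether of the target (α-methylene lactone) | C=C1C(=O)O[C@@H]2/C=C(/CO[Si](C)(C)C(C)(C)C)C(=O)/C=C/[C@](C)(O[Si](CC)(CC)CC)C[C@@H](OC(=O)[C@H](C)CC)[C@@H]12 | intermediate
28 | CNP0232405.1 | C=C1C(=O)O[C@@H]2/C=C(/CO)C(=O)/C=C/[C@](C)(O)C[C@@H](OC(=O)[C@H](C)CC)[C@@H]12 | target

**Totals**

Total step count: 17 (3 for the west fragment, 6 for the east fragment, 8 from the fragment union on).
Longest linear sequence: 14 steps (steps 4 to 17).

**Steps most likely to fail**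

1. Step 15. What may go wrong: the strained ten-membered acyl–alkenyl closure may be slower than intermolecular coupling, so that oligomerisation, direct dimerisation or protodestannylation consumes the substrate. Fallback, setting out from 23 and coming back at 25: the one-step CO stitching is replaced by a carbonyl-addition ring closure at C2–C3. Reductive carbonylation of the C4 iodide (Pd(PPh3)4, CO, Bu3SnH added slowly, THF, 50 °C) would give the C3 aldehyde F1; iododestannylation (I2, CH2Cl2, 0 °C) would give the E alkenyl iodide F2; a Nozaki–Hiyama–Kishi cyclisation (CrCl2, NiCl2 cat., DMSO/THF, high dilution) would close the ring to the C3 carbinol F3 as both epimers; Dess–Martin periodinane would then oxidise it to 25.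

2. Step 13. What may go wrong: the stabilised carbanion may be too weak a nucleophile for the epoxide, may attack C8 instead (six-membered lactone), or the freed C8 alkoxide may shift the lactone or the phosphoryl group. Fallback, setting out from 16 and coming back at 23: the C7–C11 bond is made by carbene addition instead of displacement. Steglich esterification of 16 with 18 would give the allylic phosphonoacetate F4, and diazo transfer (4-acetamidobenzenesulfonyl azide, DBU, MeCN) the diazo ester F5. Rh2(OAc)4-catalysed intramolecular cyclopropanation of the E C7=C8 alkene would give the phosphono cyclopropane lactone F6, with the C6 substituent expected on the convex face. Caesium (2R)-2-methylbutanoate (from 21 and Cs2CO3, DMSO, 60 °C) would then open the doubly activated cyclopropane at C8 with inversion (homoconjugate addition) and give 23 directly, with the same C7/C8 relationship as the epoxide route.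

3. Step 10. What may go wrong: poor facial selectivity at C6 with the β-iodoenal, or methyl transfer from zinc competing with alkenyl transfer. Fallback, setting out from 13 and 5 and coming back at 17: reagent control in the addition is given up and the epoxidation resolves C6. Alkenylzinc 15, added in the presence of achiral 2-(dimethylamino)ethanol, would give 16 together with its C6 epimer F7. In step 11 only 16 is matched to the D-(−)-tartrate reagent and is epoxidised to 17. The unreacted C6 epimer is recovered, oxidised with MnO2 to the dienone F8 and returned to the mixture of both alcohols by Luche reduction (NaBH4, CeCl3, MeOH, −78 °C) for another pass.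

**Further compounds**

F1 | step 15 | seco C3 aldehyde (iodine of 23 replaced by CHO, Z) | CCOP(=O)(OCC)[C@@H]1C(=O)O[C@H](/C=C(\C=O)CO[Si](C)(C)C(C)(C)C)[C@H]1[C@@H](C[C@@](C)(O[Si](CC)(CC)CC)/C=C/[Sn](CCCC)(CCCC)CCCC)OC(=O)[C@H](C)CC
F2 | step 15 | seco C3 aldehyde with E alkenyl iodide at C2 | CCOP(=O)(OCC)[C@@H]1C(=O)O[C@H](/C=C(\C=O)CO[Si](C)(C)C(C)(C)C)[C@H]1[C@@H](C[C@@](C)(O[Si](CC)(CC)CC)/C=C/I)OC(=O)[C@H](C)CC
F3 | step 15 | ten-membered C3 carbinol (both C3 epimers) | CCOP(=O)(OCC)[C@@H]1C(=O)O[C@@H]2/C=C(/CO[Si](C)(C)C(C)(C)C)C(O)/C=C/[C@](C)(O[Si](CC)(CC)CC)C[C@@H](OC(=O)[C@H](C)CC)[C@@H]12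
F4 | step 13 | C6 2-(diethoxyphosphoryl)acetate of 16 | CCOP(=O)(OCC)CC(=O)O[C@H](/C=C(\I)CO[Si](C)(C)C(C)(C)C)/C=C/C[C@@](C)(O[Si](CC)(CC)CC)/C=C/[Sn](CCCC)(CCCC)CCCC
F5 | step 13 | C6 2-diazo-2-(diethoxyphosphoryl)acetate of 16 | CCOP(=O)(OCC)C(=[N+]=[N-])C(=O)O[C@H](/C=C(\I)CO[Si](C)(C)C(C)(C)C)/C=C/C[C@@](C)(O[Si](CC)(CC)CC)/C=C/[Sn](CCCC)(CCCC)CCCC
F6 | step 13 | 1-(diethoxyphosphoryl)-3-oxabicyclo[3.1.0]hexan-2-one (C11 bonded to C7 and C8) | CCOP(=O)(OCC)[C@]12C(=O)O[C@H](/C=C(\I)CO[Si](C)(C)C(C)(C)C)[C@H]1[C@@H]2C[C@@](C)(O[Si](CC)(CC)CC)/C=C/[Sn](CCCC)(CCCC)CCCC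
F7 | step 10 | C6 epimer of 16 | O[C@@H](/C=C(\I)CO[Si](C)(C)C(C)(C)C)/C=C/C[C@@](C)(O[Si](CC)(CC)CC)/C=C/[Sn](CCCC)(CCCC)CCCC
F8 | step 10 | cross-conjugated dienone (C6 ketone of 16) | O=C(/C=C(\I)CO[Si](C)(C)C(C)(C)C)/C=C/C[C@@](C)(O[Si](CC)(CC)CC)/C=C/[Sn](CCCC)(CCCC)CCCC
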